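The quinone ring is built from two malonyl-type C3 units, O–C–C(C21H43)–C–O and O–C–C(CH3)–C–O, which are joined only through two bonds between oxygen-bearing ring carbons (each C=O carbon to the adjacent C–OH carbon). Both bonds unite carbons of like, acyl polarity. The methyl-bearing unit is therefore reversed in polarity as the 1,3-dilithio bis(1,3-dithiane) of methylmalonaldehyde, and the chain-bearing unit is used as (chlorocarbonyl)henicosylketene, a malonyl dication equivalent without an acidic C–H. One [3+3] double acylation closes the carbocycle at the tetraketone oxidation level, so that dithiane hydrolysis alone gives the dihydroxyquinone, the tautomer of the cyclohexane-1,2,4,5-tetraone.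

Key step: step 4

Remark: the target has no stereocentre. 2,5-Dihydroxy-1,4-benzoquinones are the stable enol tautomers of cyclohexane-1,2,4,5-tetraones, so a precursor at the tetraketone oxidation level is assumed to tautomerise spontaneously to the target. Compounds 1, 2 and 4 are taken as commercial.

Step 1
Reactants: 1 1,1,3,3-tetraethoxy-2-methylpropane; 2 propane-1,3-dithiol
Product: 3 2,2'-(ethane-1,1-diyl)bis(1,3-dithiane)
Conditions: 2 (2.1 equiv in all), BF3·OEt2 (cat.), AcOH/CHCl3, 0 °C → rt
Reagents that add atoms: propane-1,3-dithiol (the second equivalent of 2), SCCCS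
Why: Acid-catalysed transthioacetalisation should exchange each of the two diethyl acetals for the favoured cyclic 1,3-dithiane, one molecule of dithiol being consumed per acetal carbon (dithioacetal formation).

Step 2
Reactants: 4 tricosanoic acid
Product: 6 2-henicosylpropanedioic acid (henicosylmalonic acid), via dilithium tricos-1-ene-1,1-diolate 5 (not isolated)
Conditions: LiN(i-Pr)2 (LDA, 2.2 equiv), THF/DMPU, 0 → 45 °C; CO2 (g), −78 °C → rt; then 2 M HCl, 0 °C
Reagents that add atoms: carbon dioxide, O=C=O
Why: Two equivalents of amide base should convert the acid into its enediolate, whose α-carbon is carboxylated by CO2 (carboxylation of a carboxylic acid dianion, a reaction type known for long-chain fatty acids).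

Step 3
Reactants: 6 2-henicosylpropanedioic acid
Product: 8 2-henicosyl-3-oxoprop-2-enoyl chloride [(chlorocarbonyl)henicosylketene], via 2-henicosylpropanedioyl dichloride 7 (not isolated)
Conditions: SOCl2 (excess, neat), 75 °C; evaporate; then 110 °C, reduced pressure, until HCl evolution stops; crude 8 taken up in dry THF
Reagents that add atoms: thionyl chloride, O=S(Cl)Cl
Why: Thionyl chloride should give the malonyl dichloride, which loses HCl from its doubly activated C–H on heating (thermal dehydrochlorination, the usual preparation of (chlorocarbonyl)ketenes from monosubstituted malonic acids).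

Step 4
Reactants: 3 2,2'-(ethane-1,1-diyl)bis(1,3-dithiane); 8 2-henicosyl-3-oxoprop-2-enoyl chloride
Product: 11 2-henicosyl-3-hydroxy-5-methylcyclohex-2-en-1-one carrying spiro-fused 1,3-dithiane rings at C4 and C6 (racemic), via 2,2'-(ethane-1,1-diyl)bis(2-lithio-1,3-dithiane) 9 (not isolated), via ring-open lithio acylketene 10 (not isolated)
Conditions: 3, n-BuLi (2.1 equiv), THF, −25 °C; then this solution and 8 in THF added simultaneously and slowly to THF at −70 °C (high dilution), → 0 °C; 1 M HCl
Reagents that add atoms: none
Why: Proposed new method: a [3+3] double nucleophilic acylation in which the 1,3-bis(acyl anion) equivalent 9 attacks both electrophilic carbons of the malonyl dication equivalent 8; whichever terminus reacts first (addition to the ketene carbon followed by E1cB loss of chloride, or substitution at the acid chloride), the same acylketene 10 should result, and its remaining C–Li then adds to the ketene carbon in a 6-exo-dig closure that delivers 11 as its lithium 1,3-diketonate. The closest known reactions are the Corey–Seebach acylation of 2-lithio-1,3-dithianes by acid chlorides, the addition of organolithiums to ketenes to give enolates, the ring-forming bis-alkylation of 1,3-bis(dithianyl) dianions by dihalides, and the cyclocondensations of (chlorocarbonyl)ketenes with 1,3-dinucleophiles. The step needs cross-union of the two C3 units, which the opposite polarity of 8 and 9 secures, and ring closure in place of oligomerisation, which the 1,3-spacing of the two carbanions and slow simultaneous addition at high dilution should favour. Enolisation cannot quench 9 because 8 has no C–H between its two carbonyl carbons, and over-addition is not expected because the product is formed as an unreactive enolate. The CH(CH3) carbon is stereogenic only in the enol form of 11 (uncontrolled, racemic) and this centre disappears in step 5.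

Step 5
Reactants: 11 2-henicosyl-3-hydroxy-5-methylcyclohex-2-en-1-one carrying spiro-fused 1,3-dithiane rings at C4 and C6
Product: 12 2,5-dihydroxy-3-henicosyl-6-methylcyclohexa-2,5-diene-1,4-dione (target)
Conditions: Hg(ClO4)2·3H2O (2.5 equiv), CaCO3, THF/H2O, 0 °C → rt; then 1 M HCl
Reagents that add atoms: water, O
Why: Thiophilic Hg(ClO4)2 (divalent mercury) should ionise the C–S bonds so that water hydrolyses both dithioketals (mercury-assisted dethioketalisation), and the liberated tetraketone should enolise at both ring C–H positions to the dihydroxyquinone without any redox step.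

Compound list

1 | 1,1,3,3-tetraethoxy-2-methylpropane | CCOC(OCC)C(C)C(OCC)OCC | starting material
2 | propane-1,3-dithiol | SCCCS | starting material
3 | 2,2'-(ethane-1,1-diyl)bis(1,3-dithiane) | CC(C1SCCCS1)C1SCCCS1 | intermediate
4 | tricosanoic acid | CCCCCCCCCCCCCCCCCCCCCCC(=O)O | starting material
5 | dilithium tricos-1-ene-1,1-diolate (dianion of 4, not isolated) | CCCCCCCCCCCCCCCCCCCCCC=C(O[Li])O[Li] | intermediate
6 | 2-henicosylpropanedioic acid | CCCCCCCCCCCCCCCCCCCCCC(C(=O)O)C(=O)O | intermediate
7 | 2-henicosylpropanedioyl dichloride (not isolated) | CCCCCCCCCCCCCCCCCCCCCC(C(=O)Cl)C(=O)Cl | intermediate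
8 | 2-henicosyl-3-oxoprop-2-enoyl chloride, (chlorocarbonyl)henicosylketene | CCCCCCCCCCCCCCCCCCCCCC(=C=O)C(=O)Cl | intermediate
9 | 2,2'-(ethane-1,1-diyl)bis(2-lithio-1,3-dithiane) (not isolated) | CC(C1([Li])SCCCS1)C1([Li])SCCCS1 | intermediate
10 | 2-henicosyl-1-{2-[1-(2-lithio-1,3-dithian-2-yl)ethyl]-1,3-dithian-2-yl}prop-2-ene-1,3-dione, ring-open lithio acylketene (not isolated) | CCCCCCCCCCCCCCCCCCCCCC(=C=O)C(=O)C1(SCCCS1)C(C)C1([Li])SCCCS1 | intermediate
11 | 2-henicosyl-3-hydroxy-5-methylcyclohex-2-en-1-one with spiro-fused 1,3-dithiane rings at C4 and C6 (enol form of 3-henicosyl-6-methylcyclohexane-1,2,4,5-tetraone 1,5-bis(propane-1,3-diyl dithioketal), racemic) | CCCCCCCCCCCCCCCCCCCCCC1=C(O)C2(SCCCS2)C(C)C2(SCCCS2)C1=O | intermediate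
12 | 2,5-dihydroxy-3-henicosyl-6-methylcyclohexa-2,5-diene-1,4-dione | CCCCCCCCCCCCCCCCCCCCCC1=C(O)C(=O)C(C)=C(O)C1=O | target

Total step count: 5. Longest linear sequence: 4 steps (4 → 6 → 8 → 11 → 12); the other branch (1 + 2 → 3) joins in step 4.

Steps most likely to fail

Step 4 (labelled step). Intermolecular acylation may outrun ring closure and give oligomers, the acylketene may self-condense, or 9 may abstract a proton from the chain CH2 next to the ketene carbon. The fallback uses known chemistry only, sets out from 9 (with 5 as the second partner) and returns to the route at 11. The dianion 9 is added to excess ethyl chloroformate (THF, −78 °C) to give diethyl 2,2'-(ethane-1,1-diyl)bis(1,3-dithiane-2-carboxylate) F1 (Corey–Seebach acylation, which still makes both carbonyl–carbonyl bonds in one operation). F1, used in excess, is acylated once by the enediolate 5 (2 equiv, THF/DMPU; Claisen-type acylation of a carboxylic acid dianion) to give, after acidification, 3-{2-[1-(2-ethoxycarbonyl-1,3-dithian-2-yl)ethyl]-1,3-dithian-2-yl}-2-henicosyl-3-oxopropanoic acid F2. This β-keto acid should lose CO2 on gentle warming to give ethyl 2-[1-(2-tricosanoyl-1,3-dithian-2-yl)ethyl]-1,3-dithiane-2-carboxylate F3. KOt-Bu in THF should then close the ring by acylation of the ketone enolate on the remaining ester (Dieckmann-type 6-exo-trig cyclisation of a δ-keto ester to a cyclohexane-1,3-dione), giving 11.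

Step 3. Dehydrochlorination may stay incomplete, or the waxy ketene may oligomerise on heating or hydrolyse with adventitious moisture. The fallback sets out from 6 and returns to the route at 11 through 10. Compound 6 is esterified with 2,4,6-trichlorophenol and POCl3 (100 °C) to the crystallisable active ester bis(2,4,6-trichlorophenyl) 2-henicosylpropanedioate F4. NaH (1 equiv, THF, 0 °C) gives its sodium enolate, which should stand in E1cB equilibrium with 2,4,6-trichlorophenoxide and 2,4,6-trichlorophenyl 2-henicosyl-3-oxoprop-2-enoate F5, the aryloxycarbonyl analogue of 8, generated without heating and without acid. Slow addition of 9 under the conditions of step 4 should trap F5, expel the second aryloxide to give the same acylketene 10, and close the ring to 11.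

Step 5. Hydrolysis of two hindered, carbonyl-flanked dithioketals may stop halfway, and the free enol and the acidic product may be mercurated or held as metal chelates. The fallback sets out from 11 and returns to the route at 12. The enol is first capped with TMSCHN2 (MeOH/toluene, rt) to give 2-henicosyl-3-methoxy-5-methylcyclohex-2-en-1-one with spiro-fused 1,3-dithiane rings at C4 and C6 F6 (one racemate, since the two possible enol ethers are mirror images). The dithioketals are then cleaved oxidatively without metal by PhI(OCOCF3)2 in aqueous MeCN (0 °C), which should give 2-henicosyl-6-hydroxy-3-methoxy-5-methylcyclohexa-2,5-diene-1,4-dione F7. Hydrolysis of this vinylogous ester with aqueous NaOH in THF, then acidification, gives 12.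

Further compounds

F1 | step 4 | diethyl 2,2'-(ethane-1,1-diyl)bis(1,3-dithiane-2-carboxylate) | CCOC(=O)C1(SCCCS1)C(C)C1(SCCCS1)C(=O)OCC
F2 | step 4 | 3-{2-[1-(2-ethoxycarbonyl-1,3-dithian-2-yl)ethyl]-1,3-dithian-2-yl}-2-henicosyl-3-oxopropanoic acid | CCCCCCCCCCCCCCCCCCCCCC(C(=O)O)C(=O)C1(SCCCS1)C(C)C1(SCCCS1)C(=O)OCC
F3 | step 4 | ethyl 2-[1-(2-tricosanoyl-1,3-dithian-2-yl)ethyl]-1,3-dithiane-2-carboxylate | CCCCCCCCCCCCCCCCCCCCCCC(=O)C1(SCCCS1)C(C)C1(SCCCS1)C(=O)OCC
F4 | step 3 | bis(2,4,6-trichlorophenyl) 2-henicosylpropanedioate | CCCCCCCCCCCCCCCCCCCCCC(C(=O)Oc1c(Cl)cc(Cl)cc1Cl)C(=O)Oc1c(Cl)cc(Cl)cc1Cl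
F5 | step 3 | 2,4,6-trichlorophenyl 2-henicosyl-3-oxoprop-2-enoate | CCCCCCCCCCCCCCCCCCCCCC(=C=O)C(=O)Oc1c(Cl)cc(Cl)cc1Cl
F6 | step 5 | 2-henicosyl-3-methoxy-5-methylcyclohex-2-en-1-one with spiro-fused 1,3-dithiane rings at C4 and C6 | CCCCCCCCCCCCCCCCCCCCCC1=C(OC)C2(SCCCS2)C(C)C2(SCCCS2)C1=O
F7 | step 5 | 2-henicosyl-6-hydroxy-3-methoxy-5-methylcyclohexa-2,5-diene-1,4-dione | CCCCCCCCCCCCCCCCCCCCCC1=C(OC)C(=O)C(C)=C(O)C1=O
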